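**Retrosynthetic overview**
1. Target 8 ⇐ 7: cis-addition of H2 to the C1=C2 bond from the face opposite the C3 methyl (sets C1 and C2, all-cis).
2. 7 ⇐ 5: ring B is closed by acid cyclodehydration of a 1,4-diarylbutan-1-one (C1–C8a bond, then loss of water).
3. 5 ⇐ 3: the carbonyl C–O bond is made by oxidising one of the two enantiotopic benzylic CH2 groups of a meso diarylbutane; this choice fixes the absolute configuration at C3.
4. 3 ⇐ 1 + 2: the four aryl methyl ether C–O bonds come from O-methylation of nordihydroguaiaretic acid (NDGA).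
5. Ring order: both benzene rings arrive with 1; the only ring built is the saturated ring B (step 3).

Assumptions: commercial NDGA is the meso isomer; in step 2 the sense of induction cannot be predicted, so the catalyst enantiomer that attacks the required CH2 is chosen from one screening run. TIPS-pdp = N,N'-bis{[5-(triisopropylsilyl)pyridin-2-yl]methyl}-2,2'-bipyrrolidine.

**Step 1**
Reactants: 1 nordihydroguaiaretic acid (meso); 2 iodomethane
Product: 3 (2R,3S)-1,4-bis(3,4-dimethoxyphenyl)-2,3-dimethylbutane (meso)
Conditions: MeI (6 equiv), K2CO3 (6 equiv), acetone, reflux, N2, 16 h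
Reagents that add atoms: iodomethane, CI
Why: Williamson ether synthesis (phenoxide SN2 on MeI) installs all four methoxy groups of the target; no stereocentre is touched, and exclusion of air prevents catechol oxidation to quinone.

**Step 2**
Reactants: 3 (2R,3S)-1,4-bis(3,4-dimethoxyphenyl)-2,3-dimethylbutane
Product: 5 (2R,3R)-1,4-bis(3,4-dimethoxyphenyl)-2,3-dimethylbutan-1-one, via benzylic alcohol 4 (not isolated)
Conditions: [Mn(OTf)2(TIPS-pdp)] (2 mol%, used as whichever enantiomer delivers 5), H2O2 (50% aq., 2.5 equiv, syringe pump 2 h), 2,2-dimethylbutanoic acid (5 equiv), MeCN/CH2Cl2 4:1, −40 °C; stopped at about 75% conversion, 3 recovered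
Reagents that add atoms: hydrogen peroxide, OO
Why: Proposed new method: enantiotopic-group-selective benzylic C–H oxygenation of a meso 1,4-diarylbutane. The carboxylate-bound oxomanganese species (manganese formally pentavalent) abstracts a benzylic hydrogen inside the chiral pocket and returns OH by rebound, and 4 is oxidised on to the ketone in the same flask. The two ArCH2 groups sit next to centres of opposite configuration, so the chiral oxidant tells them apart as it would the enantiomers of a racemic ArCH2–CH(Me)R substrate. Oxidising only the CH2 next to the (S)-centre leaves the (R)-centre as C3 of 5 and so fixes the absolute configuration. Over-oxidation of the minor enantiomer at its remaining, favoured CH2 to the diketone should raise the ee of 5. C2 of 5 is epimerisable, which does not matter because it becomes sp2 in step 3. Closest known reactions: manganese aminopyridine/H2O2 enantioselective benzylic hydroxylation, the desymmetrising CH2-to-C=O oxidation of spirocyclic indanes and tetralins, and Mn(salen) enantiotopic C–H hydroxylation of meso tetrahydrofurans.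

**Step 3**
Reactants: 5 (2R,3R)-1,4-bis(3,4-dimethoxyphenyl)-2,3-dimethylbutan-1-one
Product: 7 (3R)-1-(3,4-dimethoxyphenyl)-6,7-dimethoxy-2,3-dimethyl-3,4-dihydronaphthalene, via tetralol 6 (not isolated)
Conditions: TsOH·H2O (0.2 equiv), toluene, reflux (Dean–Stark), N2, 3 h
Reagents that add atoms: none
Why: Bradsher-type cyclodehydration (intramolecular Friedel–Crafts hydroxyalkylation, then E1 loss of water): the alkyl-bearing veratryl ring attacks the protonated ketone para to its 3-methoxy group to close the six-membered ring B, and the diaryl cation loses the C2 proton to give the conjugated tetrasubstituted alkene; C3 is not involved and keeps its R configuration.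

**Step 4**
Reactants: 7 (3R)-1-(3,4-dimethoxyphenyl)-6,7-dimethoxy-2,3-dimethyl-3,4-dihydronaphthalene
Product: 8 (1S,2R,3R)-1-(3,4-dimethoxyphenyl)-6,7-dimethoxy-2,3-dimethyl-1,2,3,4-tetrahydronaphthalene (all-cis, the target)
Conditions: H2 (4 atm), Pd(OH)2/C (20 wt%), EtOAc/EtOH 1:1, rt, 24 h
Reagents that add atoms: none
Why: Heterogeneous syn-hydrogenation: the C3 methyl sits pseudoaxial (A1,2 strain with the C2 methyl) and blocks one face, so both hydrogens add to the opposite face and the C1 aryl and C2 methyl end up cis to the C3 methyl, giving 1S,2R.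

**Compound list**
1 | nordihydroguaiaretic acid, 4,4'-[(2R,3S)-2,3-dimethylbutane-1,4-diyl]dibenzene-1,2-diol (meso) | Oc1ccc(C[C@H](C)[C@H](C)Cc2ccc(O)c(O)c2)cc1O | starting material
2 | iodomethane | CI | starting material
3 | (2R,3S)-1,4-bis(3,4-dimethoxyphenyl)-2,3-dimethylbutane (meso) | COc1ccc(C[C@H](C)[C@H](C)Cc2ccc(OC)c(OC)c2)cc1OC | intermediate
4 | (2R,3R)-1,4-bis(3,4-dimethoxyphenyl)-2,3-dimethylbutan-1-ol, carbinol centre either configuration (not isolated) | COc1ccc(C(O)[C@H](C)[C@H](C)Cc2ccc(OC)c(OC)c2)cc1OC | intermediate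
5 | (2R,3R)-1,4-bis(3,4-dimethoxyphenyl)-2,3-dimethylbutan-1-one | COc1ccc(C(=O)[C@H](C)[C@H](C)Cc2ccc(OC)c(OC)c2)cc1OC | intermediate
6 | (2R,3R)-1-(3,4-dimethoxyphenyl)-6,7-dimethoxy-2,3-dimethyl-1,2,3,4-tetrahydronaphthalen-1-ol, C1 either configuration (not isolated) | COc1ccc(C2(O)[C@H](C)[C@H](C)Cc3cc(OC)c(OC)cc32)cc1OC | intermediate
7 | (3R)-1-(3,4-dimethoxyphenyl)-6,7-dimethoxy-2,3-dimethyl-3,4-dihydronaphthalene | COc1ccc(C2=C(C)[C@H](C)Cc3cc(OC)c(OC)cc32)cc1OC | intermediate
8 | (1S,2R,3R)-1-(3,4-dimethoxyphenyl)-6,7-dimethoxy-2,3-dimethyl-1,2,3,4-tetrahydronaphthalene | COc1ccc([C@H]2c3cc(OC)c(OC)cc3C[C@@H](C)[C@H]2C)cc1OC | target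

**Step count:** 4 steps in total; longest linear sequence 4 steps.

**Steps most likely to fail**

Step 2 (the proposed new method). The risks are insufficient discrimination of the two CH2 groups, hydroxylation of the electron-rich rings, and over-oxidation to the diketone. The fallback uses known chemistry and sets out from 3. Non-selective benzylic mono-oxidation (t-BuOOH, Rh2(cap)4 1 mol%, NaHCO3, DCE, 40 °C, stopped near half conversion, 3 recycled) gives the racemic ketone, that is 5 together with its enantiomer (2S,3S)-1,4-bis(3,4-dimethoxyphenyl)-2,3-dimethylbutan-1-one F1. Cyclodehydration as in step 3 passes through 6 and its enantiomer (2S,3S)-1-(3,4-dimethoxyphenyl)-6,7-dimethoxy-2,3-dimethyl-1,2,3,4-tetrahydronaphthalen-1-ol F2, neither isolated. It gives the racemic dihydronaphthalene, 7 plus (3S)-1-(3,4-dimethoxyphenyl)-6,7-dimethoxy-2,3-dimethyl-3,4-dihydronaphthalene F3. Preparative SFC on an amylose tris(3,5-dimethylphenylcarbamate) phase removes F3, and the path comes back to the route at 7.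

Step 3. The aryl ketone is electron-rich and therefore a weak electrophile; prolonged acid may also cause alkene migration or aromatisation. The fallback sets out from 5 and reverses the polarity of ring closure. Iodination of the alkyl-bearing ring para to its 3-methoxy group (NIS, TFA cat., MeCN, 0 °C) gives (2R,3R)-1-(3,4-dimethoxyphenyl)-4-(2-iodo-4,5-dimethoxyphenyl)-2,3-dimethylbutan-1-one F4. Iodine–lithium exchange (n-BuLi, THF, −100 °C) followed by 6-exo addition of the aryllithium to the ketone (Parham-type anionic cyclisation) gives the tetralol after aqueous work-up. The path comes back to the route at 6, which is dehydrated to 7 with TsOH (5 mol%, CH2Cl2, rt).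

Step 4. The risks are modest facial selectivity and Pd-mediated double-bond migration, which would erode C3. The fallback sets out from 7 and goes directly to 8, replacing substrate control by catalyst control: homogeneous hydrogenation with [Ir(cod)(tBu-PHOX)]BArF (whichever enantiomer is matched with the C3 methyl bias), H2 50 bar, CH2Cl2, rt. This does not isomerise the alkene. No new compound is made on this path.

**Further compounds**
F1 | step 2 | (2S,3S)-1,4-bis(3,4-dimethoxyphenyl)-2,3-dimethylbutan-1-one | COc1ccc(C(=O)[C@@H](C)[C@@H](C)Cc2ccc(OC)c(OC)c2)cc1OC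
F2 | step 2 | (2S,3S)-1-(3,4-dimethoxyphenyl)-6,7-dimethoxy-2,3-dimethyl-1,2,3,4-tetrahydronaphthalen-1-ol, C1 either configuration | COc1ccc(C2(O)[C@@H](C)[C@@H](C)Cc3cc(OC)c(OC)cc32)cc1OC
F3 | step 2 | (3S)-1-(3,4-dimethoxyphenyl)-6,7-dimethoxy-2,3-dimethyl-3,4-dihydronaphthalene | COc1ccc(C2=C(C)[C@@H](C)Cc3cc(OC)c(OC)cc32)cc1OC
F4 | step 3 | (2R,3R)-1-(3,4-dimethoxyphenyl)-4-(2-iodo-4,5-dimethoxyphenyl)-2,3-dimethylbutan-1-one | COc1ccc(C(=O)[C@H](C)[C@H](C)Cc2cc(OC)c(OC)cc2I)cc1OC
F0 | step 4 | none | none
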